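Ring A of the target (C1 ketone, C2 methoxy enol ether, C3 aryl, spiro C4, C5 methoxy/aryl) is a 4-oxy-5-alkoxycyclopent-2-enone with the C4–O and C5–OMe bonds trans: the signature of a 4-pyranone photoproduct. The plan contracts a kojic-acid-derived 3,6-diaryl-5-acyloxy-2-(chloromethyl)-4-pyranone, whose ring oxygen bridges the future C3 and C4. Irradiation in methanol forms the C3–C4 bond by 4π electrocyclisation; methanol caps C5 anti to the transient oxirane, which then opens to the C4 alcohol. One operation gives the carbocycle, both stereocentres and the C5 ether. The acyl group, a camphanate, steers the capture and makes the two ring antipodes separable diastereomers.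

Key step: step 6

Remark on conventions and one assumption: ring-contracted compounds carry the ring A locants defined above (C1 ketone to C5), pyranones carry kojic acid locants, and the TIPS-protected arylboronate is assumed to need preparation (step 2).

Step 1
Reactants: 1 kojic acid (5-hydroxy-2-(hydroxymethyl)-4H-pyran-4-one)
Product: 2 3,6-dibromo-5-hydroxy-2-(hydroxymethyl)-4H-pyran-4-one
Conditions: NBS (2.1 equiv), MeCN, 0 °C to rt, dark
Reagents that add atoms: N-bromosuccinimide, O=C1CCC(=O)N1Br
Why: Electrophilic (SEAr-type) bromination of the electron-rich hydroxypyranone at its only two ring C–H positions, C6 (ortho to the enolic 5-OH) and C3 (α-carbon of the vinylogous ester).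

Step 2
Reactants: 3 4-(4,4,5,5-tetramethyl-1,3,2-dioxaborolan-2-yl)phenol
Product: 4 triisopropyl[4-(4,4,5,5-tetramethyl-1,3,2-dioxaborolan-2-yl)phenoxy]silane
Conditions: TIPSCl, imidazole, DMF, rt
Reagents that add atoms: chlorotriisopropylsilane, CC(C)[Si](Cl)(C(C)C)C(C)C
Why: Silylation of a phenol; the bulky TIPS ether should survive aqueous base, acid chloride and alkoxide in later steps and is removed by fluoride at the end.

Step 3
Reactants: 2 3,6-dibromo-5-hydroxy-2-(hydroxymethyl)-4H-pyran-4-one; 4 TIPS-protected arylboronate (2.4 equiv)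
Product: 5 5-hydroxy-2-(hydroxymethyl)-3,6-bis[4-(triisopropylsilyloxy)phenyl]-4H-pyran-4-one
Conditions: Pd(OAc)2 (5 mol %), SPhos (10 mol %), K3PO4, 1,4-dioxane/H2O (5:1), 80 °C; aq NH4Cl work-up
Reagents that add atoms: none
Why: Twofold Suzuki–Miyaura coupling that puts the same aryl group on both C–Br carbons (C3 is a 3-halochromone-like position as used for isoflavones, C6 a 2-halo-3-hydroxypyranone position); free hydroxyl groups are tolerated with excess base.

Step 4
Reactants: 5 5-hydroxy-2-(hydroxymethyl)-3,6-bis[4-(triisopropylsilyloxy)phenyl]-4H-pyran-4-one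
Product: 6 2-(chloromethyl)-5-hydroxy-3,6-bis[4-(triisopropylsilyloxy)phenyl]-4H-pyran-4-one
Conditions: SOCl2 (1.5 equiv), CH2Cl2, 0 °C to rt
Reagents that add atoms: thionyl chloride, O=S(Cl)Cl
Why: Chlorodehydroxylation of the primary pyranylmethyl alcohol through its chlorosulfite, the transformation that converts kojic acid into chlorokojic acid; the enolic 5-OH is a vinylogous acid and is not replaced.

Step 5
Reactants: 6 2-(chloromethyl)-5-hydroxy-3,6-bis[4-(triisopropylsilyloxy)phenyl]-4H-pyran-4-one
Product: 7 2-(chloromethyl)-4-oxo-3,6-bis[4-(triisopropylsilyloxy)phenyl]-4H-pyran-5-yl (1S,4R)-camphanate (ester of (1S,4R)-4,7,7-trimethyl-3-oxo-2-oxabicyclo[2.2.1]heptane-1-carboxylic acid)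
Conditions: (1S)-(−)-camphanic chloride (1.2 equiv), i-Pr2NEt, DMAP (cat.), CH2Cl2, 0 °C
Reagents that add atoms: (1S)-(−)-camphanic chloride, O=C(Cl)[C@@]12CC[C@@](C)(C(=O)O1)C2(C)C
Why: DMAP-catalysed O-acylation of the only remaining hydroxyl group, the acidic enol; the camphanoyl unit is the electron-poor, hindered and enantiopure acyl group that step 6 needs.

Step 6
Reactants: 7 pyranone camphanate
Product: 10 (4S,5R)-4-(chloromethyl)-4-hydroxy-5-methoxy-3,5-bis[4-(triisopropylsilyloxy)phenyl]cyclopent-2-en-1-one 2-O-(1S,4R)-camphanate, via oxyallyl zwitterion 8 (not isolated), via methanol adduct enol 9 (not isolated)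
Conditions: hν (medium-pressure Hg lamp, Pyrex filter, λ > 300 nm), degassed MeOH (5 mM), 0 °C, stopped short of full conversion; then SiO2 chromatography (removes the (4R,5S) diastereomer)
Reagents that add atoms: methanol, CO
Why: Photochemical ring contraction of a 4-pyranone with solvent capture, the known behaviour of substituted 4-pyranones irradiated in hydroxylic solvents: excitation triggers a disrotatory 4π electrocyclisation of the cross-conjugated dienone that bonds the two carbons flanking the ring oxygen (future C3 and C4), so the six-membered ring contracts to the five-membered carbocycle of zwitterion 8 and the former ring oxygen is left as a transient cis-fused oxirane across C3–C4. The oxyallyl cation of 8 ends at C2 and C5; the acyloxy group makes C2 a poor cation site whereas the 4-silyloxyphenyl group stabilises charge at C5, so methanol should add at C5, on the face opposite the oxirane, to give enol 9. The enol(ate) of 9 then expels the benzylic C3–O bond of the oxirane in an E1cB-type β-elimination, which restores the C1 ketone and the C2=C3 double bond and leaves the oxygen on C4 as the tertiary alcohol of 10. C5 is set relative to C4 by this anti addition to the bicyclic zwitterion, so that C4–OH and C5–OMe are trans as in the target, while the direction of disrotation, and hence the absolute configuration at C4, is not controlled: the two ring antipodes should form in similar amounts and, because of the camphanate, are diastereomers, of which the (4S,5R) isomer 10 is separated from its (4R,5S) partner by chromatography or crystallisation and assigned against the known camphanate centres by X-ray analysis. The step needs capture at C5 instead of C2 (secured by the acyl/aryl pairing; a simple 5-methoxypyranone would be expected to ketalise at C2), trans capture (secured by the oxirane blocking one face) and trapping faster than rearrangement of 8 to an epoxycyclopentenone or a 2-pyranone (secured by methanol as solvent and by stopping short of full conversion). The hindered camphanoyl group should also be slow to migrate between the two oxygens of enol 9 and to undergo methanolysis during irradiation.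

Step 7
Reactants: 10 chlorohydrin enol camphanate
Product: 12 (4S,5R)-4-(chloromethyl)-4-hydroxy-2,5-dimethoxy-3,5-bis[4-(triisopropylsilyloxy)phenyl]cyclopent-2-en-1-one, via diosphenol 11 (not isolated)
Conditions: NaOMe (1.05 equiv), THF/MeOH, −40 °C; AcOH (1.1 equiv); then TMSCHN2, PhMe/MeOH, 0 °C
Reagents that add atoms: trimethylsilyldiazomethane, C[Si](C)(C)C=[N+]=[N-]
Why: Transesterification of the activated enol ester frees diosphenol 11 (only the aryl-conjugated C2 enol is possible because C5 is quaternary), and O-methylation of this acidic enol with the diazoalkane gives the methyl enol ether; methylating before epoxide closure avoids a diosphenolate next to an allylic epoxide, which could open it by β-elimination.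

Step 8
Reactants: 12 methyl enol ether chlorohydrin
Product: 13 (3R,4R)-4,6-dimethoxy-4,7-bis[4-(triisopropylsilyloxy)phenyl]-1-oxaspiro[2.4]hept-6-en-5-one
Conditions: t-BuOK (1.05 equiv), THF, −20 °C
Reagents that add atoms: none
Why: Intramolecular Williamson etherification (3-exo-tet SN2) of the tertiary alkoxide onto the primary chloride closes the spiro-epoxide with retention at C4, since only the CH2Cl carbon is substituted; there is no enolisable hydrogen, and closure should outrun retro-aldol opening of the β-alkoxy ketone.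

Step 9
Reactants: 13 bis-TIPS ether of the target
Product: 14 (3R,4R)-4,7-bis(4-hydroxyphenyl)-4,6-dimethoxy-1-oxaspiro[2.4]hept-6-en-5-one (target)
Conditions: TBAF (2.2 equiv), AcOH (2.2 equiv), THF, 0 °C
Reagents that add atoms: none
Why: Fluoride-mediated cleavage of the two aryl silyl ethers; the acetic acid buffer keeps the phenols protonated, protecting the epoxide and the benzylic C5 methyl ether (which a free phenoxide could expel via a quinone methide).

Compound list
1 | kojic acid, 5-hydroxy-2-(hydroxymethyl)-4H-pyran-4-one | OCc1cc(=O)c(O)co1 | starting material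
2 | 3,6-dibromo-5-hydroxy-2-(hydroxymethyl)-4H-pyran-4-one | OCc1oc(Br)c(O)c(=O)c1Br | intermediate
3 | 4-(4,4,5,5-tetramethyl-1,3,2-dioxaborolan-2-yl)phenol | CC1(C)OB(OC1(C)C)c1ccc(O)cc1 | starting material
4 | triisopropyl[4-(4,4,5,5-tetramethyl-1,3,2-dioxaborolan-2-yl)phenoxy]silane | CC(C)[Si](Oc1ccc(cc1)B1OC(C)(C)C(C)(C)O1)(C(C)C)C(C)C | intermediate
5 | 5-hydroxy-2-(hydroxymethyl)-3,6-bis[4-(triisopropylsilyloxy)phenyl]-4H-pyran-4-one | OCc1oc(-c2ccc(O[Si](C(C)C)(C(C)C)C(C)C)cc2)c(O)c(=O)c1-c1ccc(O[Si](C(C)C)(C(C)C)C(C)C)cc1 | intermediate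
6 | 2-(chloromethyl)-5-hydroxy-3,6-bis[4-(triisopropylsilyloxy)phenyl]-4H-pyran-4-one | ClCc1oc(-c2ccc(O[Si](C(C)C)(C(C)C)C(C)C)cc2)c(O)c(=O)c1-c1ccc(O[Si](C(C)C)(C(C)C)C(C)C)cc1 | intermediate
7 | 2-(chloromethyl)-4-oxo-3,6-bis[4-(triisopropylsilyloxy)phenyl]-4H-pyran-5-yl (1S,4R)-camphanate | ClCc1oc(-c2ccc(O[Si](C(C)C)(C(C)C)C(C)C)cc2)c(OC(=O)[C@@]34CC[C@@](C)(C(=O)O3)C4(C)C)c(=O)c1-c1ccc(O[Si](C(C)C)(C(C)C)C(C)C)cc1 | intermediate
8 | oxyallyl zwitterion: cyclopentenyl ring with C1–O−, cation over C2/C5 (drawn at C5), camphanoyloxy on C2, aryl on C3 and C5, CH2Cl on C4, oxirane cis-fused across C3–C4 on the face that becomes the C4–OH face | O=C(OC1=C([O-])[C+](c2ccc(O[Si](C(C)C)(C(C)C)C(C)C)cc2)[C@@]2(CCl)O[C@@]12c1ccc(O[Si](C(C)C)(C(C)C)C(C)C)cc1)[C@@]34CC[C@@](C)(C(=O)O3)C4(C)C | intermediate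
9 | methanol adduct: C1 enol with C5–OMe on the face opposite the C3–C4 oxirane | O=C(OC1=C(O)[C@@](OC)(c2ccc(O[Si](C(C)C)(C(C)C)C(C)C)cc2)[C@@]2(CCl)O[C@@]12c1ccc(O[Si](C(C)C)(C(C)C)C(C)C)cc1)[C@@]34CC[C@@](C)(C(=O)O3)C4(C)C | intermediate
10 | (4S,5R)-4-(chloromethyl)-4-hydroxy-5-methoxy-3,5-bis[4-(triisopropylsilyloxy)phenyl]cyclopent-2-en-1-one 2-O-(1S,4R)-camphanate | O=C(OC1=C(c2ccc(O[Si](C(C)C)(C(C)C)C(C)C)cc2)[C@@](O)(CCl)[C@](OC)(c2ccc(O[Si](C(C)C)(C(C)C)C(C)C)cc2)C1=O)[C@@]34CC[C@@](C)(C(=O)O3)C4(C)C | intermediate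
11 | (4S,5R)-4-(chloromethyl)-2,4-dihydroxy-5-methoxy-3,5-bis[4-(triisopropylsilyloxy)phenyl]cyclopent-2-en-1-one (diosphenol) | OC1=C(c2ccc(O[Si](C(C)C)(C(C)C)C(C)C)cc2)[C@@](O)(CCl)[C@](OC)(c2ccc(O[Si](C(C)C)(C(C)C)C(C)C)cc2)C1=O | intermediate
12 | (4S,5R)-4-(chloromethyl)-4-hydroxy-2,5-dimethoxy-3,5-bis[4-(triisopropylsilyloxy)phenyl]cyclopent-2-en-1-one | COC1=C(c2ccc(O[Si](C(C)C)(C(C)C)C(C)C)cc2)[C@@](O)(CCl)[C@](OC)(c2ccc(O[Si](C(C)C)(C(C)C)C(C)C)cc2)C1=O | intermediate
13 | (3R,4R)-4,6-dimethoxy-4,7-bis[4-(triisopropylsilyloxy)phenyl]-1-oxaspiro[2.4]hept-6-en-5-one | COC1=C(c2ccc(O[Si](C(C)C)(C(C)C)C(C)C)cc2)[C@@]2(CO2)[C@](OC)(c2ccc(O[Si](C(C)C)(C(C)C)C(C)C)cc2)C1=O | intermediate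
14 | (3R,4R)-4,7-bis(4-hydroxyphenyl)-4,6-dimethoxy-1-oxaspiro[2.4]hept-6-en-5-one | COC1=C(c2ccc(O)cc2)[C@@]2(CO2)[C@](OC)(c2ccc(O)cc2)C1=O | target

Total step count: 9. Longest linear sequence: 8 steps (1, 3, 4, 5, 6, 7, 8, 9, from kojic acid).

Steps most likely to fail

Step 6. What may go wrong: capture of the zwitterion at the wrong terminus, acyl migration in the enol, photosolvolysis of the C–Cl bond, or further photolysis of the product enone. Fallback, from 7 back to 10: irradiation in MeCN to low conversion, where no external nucleophile is present, should let zwitterion 8 rearrange. The oxirane oxygen stays bonded to C4 and walks from C3 to the cationic C5. This gives the isolable valence isomer, the 4,5-epoxycyclopent-2-enone camphanate F1, together with its ring-antipodal diastereomer, the epoxy enone camphanate F2. After separation, F1 is opened in methanol with pyridinium p-toluenesulfonate at the benzylic C5 with inversion. This gives the same trans chlorohydrin and rejoins the route at 10. F2 would lead only to the unwanted (4R,5S) diastereomer of 10 and is discarded.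

Step 1. What may go wrong: incomplete or unselective second bromination at C3, or oxidative degradation of the hydroxypyranone by excess NBS. Fallback, from 1 back to 5: one equivalent of NBS should brominate only the position ortho to the enolic hydroxyl, giving 6-bromokojic acid F3. Suzuki coupling of F3 with 4 gives the 6-aryl kojic acid F4. Its single remaining ring position is then brominated to the 3-bromo-6-aryl pyranone F5, and a second Suzuki coupling with 4 rejoins the route at 5.

Step 3. What may go wrong: sequestration of palladium by the chelating hydroxypyranonate, or loss of the silyl ethers under hot aqueous base. Fallback, from 2 back to 5: the enolic oxygen is masked (BnBr, K2CO3, DMF) as the benzyl ether dibromide F6. F6 is coupled twice with 4 under anhydrous conditions (Pd(OAc)2, SPhos, K3PO4, toluene) to the benzyl-protected diaryl pyranone F7. Hydrogenolysis (H2, Pd/C, EtOAc), the usual unmasking of kojic acid benzyl ethers, rejoins the route at 5.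

Further compounds
F1 | step 6 | 4,5-epoxy-4-(chloromethyl)-3,5-bis[4-(triisopropylsilyloxy)phenyl]cyclopent-2-en-1-one 2-O-(1S,4R)-camphanate, oxirane on the face that carries the C4 hydroxyl in 10 | O=C(OC1=C(c2ccc(O[Si](C(C)C)(C(C)C)C(C)C)cc2)[C@]2(CCl)O[C@]2(c2ccc(O[Si](C(C)C)(C(C)C)C(C)C)cc2)C1=O)[C@@]34CC[C@@](C)(C(=O)O3)C4(C)C
F2 | step 6 | ring-antipodal diastereomer of F1 (same camphanate) | O=C(OC1=C(c2ccc(O[Si](C(C)C)(C(C)C)C(C)C)cc2)[C@@]2(CCl)O[C@@]2(c2ccc(O[Si](C(C)C)(C(C)C)C(C)C)cc2)C1=O)[C@@]34CC[C@@](C)(C(=O)O3)C4(C)C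
F3 | step 1 | 6-bromo-5-hydroxy-2-(hydroxymethyl)-4H-pyran-4-one | OCc1cc(=O)c(O)c(Br)o1
F4 | step 1 | 5-hydroxy-2-(hydroxymethyl)-6-[4-(triisopropylsilyloxy)phenyl]-4H-pyran-4-one | OCc1cc(=O)c(O)c(-c2ccc(O[Si](C(C)C)(C(C)C)C(C)C)cc2)o1
F5 | step 1 | 3-bromo-5-hydroxy-2-(hydroxymethyl)-6-[4-(triisopropylsilyloxy)phenyl]-4H-pyran-4-one | OCc1oc(-c2ccc(O[Si](C(C)C)(C(C)C)C(C)C)cc2)c(O)c(=O)c1Br
F6 | step 3 | 5-(benzyloxy)-3,6-dibromo-2-(hydroxymethyl)-4H-pyran-4-one | OCc1oc(Br)c(OCc2ccccc2)c(=O)c1Br
F7 | step 3 | 5-(benzyloxy)-2-(hydroxymethyl)-3,6-bis[4-(triisopropylsilyloxy)phenyl]-4H-pyran-4-one | OCc1oc(-c2ccc(O[Si](C(C)C)(C(C)C)C(C)C)cc2)c(OCc2ccccc2)c(=O)c1-c1ccc(O[Si](C(C)C)(C(C)C)C(C)C)cc1
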